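**Strategy**

Numbering: spiro carbon C5; ring A C1(O-ester)–C2–C3(isopropenyl)–C4; ring B C6(Me)=C7–C8(=O)–C9(OAc)–C10(Me). Everything rests on cutting the C5–C4 bond. The feature exploited is that ring A holds its oxygen on C1, directly beside spiro C5, while ring B holds its alkene at C6=C7: the imprint of a semipinacol shift onto an allyl unit. A zerovalent palladium catalyst opens a C7 carbonate to a π-allyl across C5–C6–C7 and one cyclobutanol methylene shifts onto C5; this single operation grows the four-membered ring into the ring A cyclopentanone, fixes the quaternary stereocentre and places the alkene. The precursor is a ring B cyclohexenyl carbonate, carbonate trans to the C10 methyl, bearing a symmetric 3,3-dimethoxycyclobutanol on C5.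

Key step: step 12

Remark: names of spiro compounds use the locants defined above rather than lowest-locant rules, and the large/small assignment in the two oxazaborolidine reductions follows the standard transition-state model; the SMILES strings define each structure.

**Route**

Step 1
Reactants: 1 2-methylcyclohexane-1,3-dione
Product: 2 3-ethoxy-2-methylcyclohex-2-en-1-one
Conditions: EtOH, TsOH·H2O (cat.), toluene, reflux, Dean–Stark
Reagents that add atoms: ethanol, CCO
Why: Acid-catalysed O-alkylation of the symmetrical 1,3-dione (vinylogous ester formation) is driven to completion by azeotropic removal of water and creates no stereocentre.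

Step 2
Reactants: 2 3-ethoxy-2-methylcyclohex-2-en-1-one
Product: 4 rac-3-ethoxy-2,6-dimethylcyclohex-2-en-1-one, via lithium dienolate 3 (not isolated)
Conditions: LiN(iPr)2, THF, −78 °C; MeI, −78 → 0 °C
Reagents that add atoms: iodomethane, CI
Why: Kinetic deprotonation of a vinylogous ester occurs at the α′ carbon and the cross-conjugated enolate is C-methylated there (Stork–Danheiser alkylation), which puts the future C10 methyl beside the carbonyl carbon that becomes C5, the product being racemic.

Step 3
Reactants: 4 rac-3-ethoxy-2,6-dimethylcyclohex-2-en-1-one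
Product: 5 rac-3-bromo-2,4-dimethylcyclohex-2-en-1-one
Conditions: (COBr)2, DMF (cat.), CH2Cl2, 0 °C → rt
Reagents that add atoms: oxalyl bromide, O=C(Br)C(=O)Br
Why: In this halodealkoxylation of a β-alkoxy enone the oxalyl bromide acylates the only nucleophilic oxygen (the carbonyl oxygen), bromide replaces it by addition–elimination and the bromo-substituted oxocarbenium ion loses bromoethane, so bromine should arrive at the former carbonyl carbon next to the CHMe group with 1,3-transposition of the carbonyl.

Step 4
Reactants: 5 rac-3-bromo-2,4-dimethylcyclohex-2-en-1-one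
Product: 6 (1S,4S)-3-bromo-2,4-dimethylcyclohex-2-en-1-ol
Conditions: (R)-2-methyl-CBS-oxazaborolidine (20 mol%), BH3·SMe2, THF, −20 °C; MeOH; chromatographic separation from the cis (1S,4R) diastereomer
Reagents that add atoms: none
Why: Corey–Bakshi–Shibata reduction, with the α-methyl alkenyl carbon as the large group, should set the carbinol as S in both enantiomers of 5 regardless of the remote C4 methyl, so the racemate diverges into the trans (1S,4S) alcohol 6 and its separable cis diastereomer, at most half of the material being usable.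

Step 5
Reactants: 6 (1S,4S)-3-bromo-2,4-dimethylcyclohex-2-en-1-ol
Product: 7 tert-butyl{[(1S,4S)-3-bromo-2,4-dimethylcyclohex-2-en-1-yl]oxy}dimethylsilane
Conditions: TBSCl, imidazole, DMF, rt
Reagents that add atoms: tert-butyldimethylsilyl chloride, CC(C)(C)[Si](C)(C)Cl
Why: Standard imidazole-mediated silylation masks the hydroxyl against the organolithium chemistry of step 9 without touching either stereocentre.

Step 6
Reactants: 8 3-(benzyloxy)cyclobutan-1-one
Product: 9 [(3,3-dimethoxycyclobutoxy)methyl]benzene
Conditions: HC(OMe)3, MeOH, TsOH·H2O (cat.), rt; Et3N quench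
Reagents that add atoms: trimethyl orthoformate, COC(OC)OC; methanol, CO
Why: Acid-catalysed ketalization with the orthoformate as water scavenger protects the ketone as an acyclic dimethyl ketal that keeps the four-membered ring symmetric.

Step 7
Reactants: 9 [(3,3-dimethoxycyclobutoxy)methyl]benzene
Product: 10 3,3-dimethoxycyclobutan-1-ol
Conditions: H2 (1 atm), Pd on carbon (10% Pd/C), EtOAc, Et3N (trace), rt
Reagents that add atoms: none
Why: Hydrogenolysis of the benzyl ether frees the secondary alcohol under neutral conditions that leave the ketal intact.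

Step 8
Reactants: 10 3,3-dimethoxycyclobutan-1-ol
Product: 11 3,3-dimethoxycyclobutan-1-one
Conditions: nPr4N[RuO4] (5 mol%), N-methylmorpholine N-oxide, 4 Å molecular sieves, CH2Cl2, rt
Reagents that add atoms: none
Why: Ley–Griffith oxidation is neutral and non-aqueous, so the alcohol should be oxidized to the volatile cyclobutanone (used as a solution) without ketal loss or β-elimination.

Step 9
Reactants: 7 tert-butyl{[(1S,4S)-3-bromo-2,4-dimethylcyclohex-2-en-1-yl]oxy}dimethylsilane; 11 3,3-dimethoxycyclobutan-1-one
Product: 13 1-[(3S,6S)-3-{[tert-butyl(dimethyl)silyl]oxy}-2,6-dimethylcyclohex-1-en-1-yl]-3,3-dimethoxycyclobutan-1-ol, via alkenyllithium 12 (not isolated)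
Conditions: t-BuLi (2.1 equiv), Et2O, −78 °C; then 11, −78 → −40 °C; H2O
Reagents that add atoms: none
Why: Bromine–lithium exchange gives a cyclic alkenyllithium that cannot eliminate the remote silyloxy group, and its 1,2-addition to the strained, highly electrophilic cyclobutanone forms the tertiary cyclobutanol, whose carbinol carbon is not stereogenic because the ring is symmetric.

Step 10
Reactants: 13 1-[(3S,6S)-3-{[tert-butyl(dimethyl)silyl]oxy}-2,6-dimethylcyclohex-1-en-1-yl]-3,3-dimethoxycyclobutan-1-ol
Product: 14 (1S,4S)-3-(1-hydroxy-3,3-dimethoxycyclobutyl)-2,4-dimethylcyclohex-2-en-1-ol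
Conditions: Bu4NF, THF, 0 °C → rt
Reagents that add atoms: none
Why: Fluoride-mediated desilylation frees the secondary allylic alcohol while the tertiary cyclobutanol, the ketal and both stereocentres are unaffected.

Step 11
Reactants: 14 (1S,4S)-3-(1-hydroxy-3,3-dimethoxycyclobutyl)-2,4-dimethylcyclohex-2-en-1-ol; 15 methyl chloroformate
Product: 16 (1S,4S)-3-(1-hydroxy-3,3-dimethoxycyclobutyl)-2,4-dimethylcyclohex-2-en-1-yl methyl carbonate
Conditions: pyridine, DMAP (cat.), CH2Cl2, 0 °C
Reagents that add atoms: none
Why: Chloroformate acylation under pyridine discriminates the secondary allylic hydroxyl from the hindered tertiary cyclobutanol and installs the leaving group with retention at C7.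

Step 12
Reactants: 16 (1S,4S)-3-(1-hydroxy-3,3-dimethoxycyclobutyl)-2,4-dimethylcyclohex-2-en-1-yl methyl carbonate
Product: 17 (5S,10S)-3,3-dimethoxy-6,10-dimethylspiro[4.5]dec-6-en-1-one
Conditions: Pd2(dba)3·CHCl3 (5 mol%), PPh3 (20 mol%), THF, 50 °C
Reagents that add atoms: none
Why: Zerovalent palladium displaces the pseudoaxial C7 carbonate with inversion to give a π-allyl complex over C5–C6–C7, carbon dioxide is lost and the liberated methoxide deprotonates the cyclobutanol, whose ring C–C bond anti to the metal then shifts to C5 as the alkoxide becomes the C1 carbonyl, releasing the catalyst and leaving the alkene at C6=C7. The closest known reaction type is the palladium-catalysed Wagner–Meerwein (semipinacol) ring expansion of allylic carbonates of 1-alkenylcyclobutanols. Ring A is closed not by an end-to-end cyclization but by a 1,2-alkyl shift that enlarges the four-membered carbinol ring to the cyclopentanone, with relief of ring strain as driving force. The new quaternary stereocentre C5 is controlled by the C7 carbonate configuration through two inversions (C4 enters the face the carbonate left), and because the carbonate is trans to the C10 methyl that face is also the one anti to the methyl, so stereospecificity and substrate bias are matched. Site selectivity is secured because only C5 lies within reach of the migrating carbon, and no choice between migrating groups arises because the two ring methylenes of the 3,3-dimethoxycyclobutanol are equivalent; the competing path to suppress is β-hydride loss from the π-allyl to a diene.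

Step 13
Reactants: 17 (5S,10S)-3,3-dimethoxy-6,10-dimethylspiro[4.5]dec-6-en-1-one
Product: 18 (5S,10S)-6,10-dimethylspiro[4.5]dec-6-ene-1,3-dione
Conditions: 1 M aq. HCl, THF, rt
Reagents that add atoms: water, O
Why: Aqueous acid hydrolyses the dimethyl ketal to the 1,3-dione (present largely as its enol), the quaternary C5 being non-epimerizable and acidic conditions excluding retro-Claisen cleavage.

Step 14
Reactants: 18 (5S,10S)-6,10-dimethylspiro[4.5]dec-6-ene-1,3-dione
Product: 19 (5S,10S)-6,10-dimethyl-1-oxospiro[4.5]deca-2,6-dien-3-yl trifluoromethanesulfonate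
Conditions: Tf2O, Et3N, CH2Cl2, −78 °C
Reagents that add atoms: trifluoromethanesulfonic anhydride, O=S(=O)(OS(=O)(=O)C(F)(F)F)C(F)(F)F
Why: O-Sulfonylation of the delocalized dione enolate should occur at the less hindered oxygen on C3, remote from the quaternary C5, giving the enol triflate with the C1 ketone retained.

Step 15
Reactants: 19 (5S,10S)-6,10-dimethyl-1-oxospiro[4.5]deca-2,6-dien-3-yl trifluoromethanesulfonate
Product: 20 (5S,10S)-3-(1-ethoxyethenyl)-6,10-dimethylspiro[4.5]deca-2,6-dien-1-one
Conditions: tributyl(1-ethoxyethenyl)stannane, Pd(PPh3)4 (5 mol%), LiCl, THF, 65 °C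
Reagents that add atoms: tributyl(1-ethoxyethenyl)stannane, CCCC[Sn](CCCC)(CCCC)C(=C)OCC
Why: Stille coupling of the enol triflate with the 1-ethoxyvinyl stannane, a masked acetyl group, forms the C3–carbon bond under neutral conditions that tolerate the hindered ketone.

Step 16
Reactants: 20 (5S,10S)-3-(1-ethoxyethenyl)-6,10-dimethylspiro[4.5]deca-2,6-dien-1-one
Product: 22 1-[(1S,5S,10S)-1-hydroxy-6,10-dimethylspiro[4.5]deca-2,6-dien-3-yl]ethan-1-one, via dienol ether alcohol 21 (not isolated)
Conditions: (R)-2-methyl-CBS-oxazaborolidine (20 mol%), catecholborane, toluene, −78 °C; aq. NaHCO3; then 0.5 M aq. HCl, THF, 0 °C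
Reagents that add atoms: water, O
Why: Corey–Bakshi–Shibata 1,2-reduction, in which the quaternary spiro carbon C5 is the large and the vinylic C2–H the small ketone substituent, should set C1 as S (oxygen on the ring A face toward C10) by reagent control while catecholborane spares the alkenes, and brief dilute acid then hydrolyses the 2-ethoxydiene to the methyl ketone.

Step 17
Reactants: 22 1-[(1S,5S,10S)-1-hydroxy-6,10-dimethylspiro[4.5]deca-2,6-dien-3-yl]ethan-1-one
Product: 23 1-[(1S,3R,5S,10S)-1-hydroxy-6,10-dimethylspiro[4.5]dec-6-en-3-yl]ethan-1-one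
Conditions: [Rh(nbd)(dppb)]BF4 (5 mol%), H2 (40 atm), CH2Cl2, rt
Reagents that add atoms: none
Why: Hydroxyl-directed homogeneous hydrogenation with a cationic rhodium diphosphine delivers hydrogen to C2=C3 from the face of the allylic C1 hydroxyl, so the acetyl group at the new C3 stereocentre ends trans to oxygen, while the undirected, hindered C6=C7 alkene (C6 lies anti to the hydroxyl across C5) should stay untouched.

Step 18
Reactants: 23 1-[(1S,3R,5S,10S)-1-hydroxy-6,10-dimethylspiro[4.5]dec-6-en-3-yl]ethan-1-one
Product: 24 (1S,3R,5S,10S)-3-acetyl-6,10-dimethylspiro[4.5]dec-6-en-1-yl 3-methylbut-2-enoate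
Conditions: 3-methylbut-2-enoyl chloride, pyridine, DMAP (cat.), CH2Cl2, 0 °C → rt
Reagents that add atoms: 3-methylbut-2-enoyl chloride, CC(C)=CC(=O)Cl
Why: Nucleophile-catalysed acylation of the secondary alcohol installs the senecioate with retention at C1, the weak base limiting deconjugation through the vinylketene and epimerization next to the methyl ketone.

Step 19
Reactants: 24 (1S,3R,5S,10S)-3-acetyl-6,10-dimethylspiro[4.5]dec-6-en-1-yl 3-methylbut-2-enoate
Product: 25 (1S,3R,5S,10S)-6,10-dimethyl-3-(prop-1-en-2-yl)spiro[4.5]dec-6-en-1-yl 3-methylbut-2-enoate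
Conditions: Zn, CH2Br2, TiCl4, THF, 0 °C → rt
Reagents that add atoms: dibromomethane, BrCBr
Why: Lombardo–Takai methylenation is non-basic and ketone-selective, so the methyl ketone becomes the isopropenyl group without epimerizing the adjacent C3 stereocentre or attacking the ester.

Step 20
Reactants: 25 (1S,3R,5S,10S)-6,10-dimethyl-3-(prop-1-en-2-yl)spiro[4.5]dec-6-en-1-yl 3-methylbut-2-enoate
Product: 26 (1S,3R,5S,10S)-6,10-dimethyl-8-oxo-3-(prop-1-en-2-yl)spiro[4.5]dec-6-en-1-yl 3-methylbut-2-enoate
Conditions: Rh2(cap)4 (cap = caprolactamate, 1 mol%), t-BuOOH, K2CO3, CH2Cl2, rt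
Reagents that add atoms: tert-butyl hydroperoxide, CC(C)(C)OO
Why: Dirhodium-catalysed allylic oxidation with tert-butyl hydroperoxide converts the ring allylic methylene C8 of the trisubstituted C6=C7 alkene into the conjugated ketone, a preference for a ring methylene over isopropenyl and ester allylic positions that is well established for sesquiterpene dienes of this kind.

Step 21
Reactants: 26 (1S,3R,5S,10S)-6,10-dimethyl-8-oxo-3-(prop-1-en-2-yl)spiro[4.5]dec-6-en-1-yl 3-methylbut-2-enoate
Product: 27 (1S,3R,5S,9S,10R)-9-(acetyloxy)-6,10-dimethyl-8-oxo-3-(prop-1-en-2-yl)spiro[4.5]dec-6-en-1-yl 3-methylbut-2-enoate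
Conditions: Mn(OAc)3·2H2O, benzene, reflux
Reagents that add atoms: manganese triacetate, CC(=O)[O-].CC(=O)[O-].CC(=O)[O-].[Mn+3]
Why: α′-Acetoxylation of the enone with Mn(OAc)3 proceeds through the trivalent manganese enolate at C9, and acetate should enter anti to the vicinal C10 methyl to give the trans 9-acetoxy-10-methyl arrangement, which is also the thermodynamically preferred one.

**Compound list**

1 | 2-methylcyclohexane-1,3-dione | CC1C(=O)CCCC1=O | starting material
2 | 3-ethoxy-2-methylcyclohex-2-en-1-one | CCOC1=C(C)C(=O)CCC1 | intermediate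
3 | lithium 5-ethoxy-6-methylcyclohexa-1,5-dien-1-olate | CCOC1=C(C)C(O[Li])=CCC1 | intermediate
4 | rac-3-ethoxy-2,6-dimethylcyclohex-2-en-1-one | CCOC1=C(C)C(=O)C(C)CC1 | intermediate
5 | rac-3-bromo-2,4-dimethylcyclohex-2-en-1-one | CC1CCC(=O)C(C)=C1Br | intermediate
6 | (1S,4S)-3-bromo-2,4-dimethylcyclohex-2-en-1-ol | O[C@H]1CC[C@H](C)C(Br)=C1C | intermediate
7 | tert-butyl{[(1S,4S)-3-bromo-2,4-dimethylcyclohex-2-en-1-yl]oxy}dimethylsilane | CC(C)(C)[Si](C)(C)O[C@H]1CC[C@H](C)C(Br)=C1C | intermediate
8 | 3-(benzyloxy)cyclobutan-1-one | O=C1CC(OCc2ccccc2)C1 | starting material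
9 | [(3,3-dimethoxycyclobutoxy)methyl]benzene | COC1(OC)CC(OCc2ccccc2)C1 | intermediate
10 | 3,3-dimethoxycyclobutan-1-ol | COC1(OC)CC(O)C1 | intermediate
11 | 3,3-dimethoxycyclobutan-1-one | COC1(OC)CC(=O)C1 | intermediate
12 | [(3S,6S)-3-{[tert-butyl(dimethyl)silyl]oxy}-2,6-dimethylcyclohex-1-en-1-yl]lithium | CC(C)(C)[Si](C)(C)O[C@H]1CC[C@H](C)C([Li])=C1C | intermediate
13 | 1-[(3S,6S)-3-{[tert-butyl(dimethyl)silyl]oxy}-2,6-dimethylcyclohex-1-en-1-yl]-3,3-dimethoxycyclobutan-1-ol | CC(C)(C)[Si](C)(C)O[C@H]1CC[C@H](C)C(=C1C)C1(O)CC(OC)(OC)C1 | intermediate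
14 | (1S,4S)-3-(1-hydroxy-3,3-dimethoxycyclobutyl)-2,4-dimethylcyclohex-2-en-1-ol | O[C@H]1CC[C@H](C)C(=C1C)C1(O)CC(OC)(OC)C1 | intermediate
15 | methyl chloroformate | COC(=O)Cl | starting material
16 | (1S,4S)-3-(1-hydroxy-3,3-dimethoxycyclobutyl)-2,4-dimethylcyclohex-2-en-1-yl methyl carbonate | COC(=O)O[C@H]1CC[C@H](C)C(=C1C)C1(O)CC(OC)(OC)C1 | intermediate
17 | (5S,10S)-3,3-dimethoxy-6,10-dimethylspiro[4.5]dec-6-en-1-one | COC1(OC)CC(=O)[C@]2(C1)C(C)=CCC[C@@H]2C | intermediate
18 | (5S,10S)-6,10-dimethylspiro[4.5]dec-6-ene-1,3-dione | O=C1CC(=O)[C@]2(C1)C(C)=CCC[C@@H]2C | intermediate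
19 | (5S,10S)-6,10-dimethyl-1-oxospiro[4.5]deca-2,6-dien-3-yl trifluoromethanesulfonate | FC(F)(F)S(=O)(=O)OC1=CC(=O)[C@]2(C1)C(C)=CCC[C@@H]2C | intermediate
20 | (5S,10S)-3-(1-ethoxyethenyl)-6,10-dimethylspiro[4.5]deca-2,6-dien-1-one | CCOC(=C)C1=CC(=O)[C@]2(C1)C(C)=CCC[C@@H]2C | intermediate
21 | (1S,5S,10S)-3-(1-ethoxyethenyl)-6,10-dimethylspiro[4.5]deca-2,6-dien-1-ol | CCOC(=C)C1=C[C@H](O)[C@]2(C1)C(C)=CCC[C@@H]2C | intermediate
22 | 1-[(1S,5S,10S)-1-hydroxy-6,10-dimethylspiro[4.5]deca-2,6-dien-3-yl]ethan-1-one | CC(=O)C1=C[C@H](O)[C@]2(C1)C(C)=CCC[C@@H]2C | intermediate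
23 | 1-[(1S,3R,5S,10S)-1-hydroxy-6,10-dimethylspiro[4.5]dec-6-en-3-yl]ethan-1-one | CC(=O)[C@H]1C[C@H](O)[C@]2(C1)C(C)=CCC[C@@H]2C | intermediate
24 | (1S,3R,5S,10S)-3-acetyl-6,10-dimethylspiro[4.5]dec-6-en-1-yl 3-methylbut-2-enoate | CC(=O)[C@H]1C[C@H](OC(=O)C=C(C)C)[C@]2(C1)C(C)=CCC[C@@H]2C | intermediate
25 | (1S,3R,5S,10S)-6,10-dimethyl-3-(prop-1-en-2-yl)spiro[4.5]dec-6-en-1-yl 3-methylbut-2-enoate | C=C(C)[C@H]1C[C@H](OC(=O)C=C(C)C)[C@]2(C1)C(C)=CCC[C@@H]2C | intermediate
26 | (1S,3R,5S,10S)-6,10-dimethyl-8-oxo-3-(prop-1-en-2-yl)spiro[4.5]dec-6-en-1-yl 3-methylbut-2-enoate | C=C(C)[C@H]1C[C@H](OC(=O)C=C(C)C)[C@]2(C1)C(C)=CC(=O)C[C@@H]2C | intermediate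
27 | (1S,3R,5S,9S,10R)-9-(acetyloxy)-6,10-dimethyl-8-oxo-3-(prop-1-en-2-yl)spiro[4.5]dec-6-en-1-yl 3-methylbut-2-enoate | C=C(C)[C@H]1C[C@H](OC(=O)C=C(C)C)[C@]2(C1)C(C)=CC(=O)[C@@H](OC(C)=O)[C@@H]2C | target

**Step count and risks**

Total step count: 21. Longest linear sequence: 18 steps (steps 1–5 and 9–21, from 1 to 27).

The three steps most likely to fail:

Step 12. Ionization may be slow because palladium has to bind the tetrasubstituted C5=C6 alkene on the face crowded by the pseudoaxial C10 methyl. The π-allyl may then collapse by β-hydride loss to a diene instead of undergoing the shift, and stereospecificity may erode through metal–metal exchange. The fallback is a metal-free, cationic semipinacol that sets out from 14. The secondary allylic hydroxyl is acylated selectively (trifluoroacetic anhydride, 2,6-lutidine, CH2Cl2, −78 °C) to (1S,4S)-3-(1-hydroxy-3,3-dimethoxycyclobutyl)-2,4-dimethylcyclohex-2-en-1-yl trifluoroacetate F1. F1 is ionized in hexafluoroisopropanol buffered with 2,6-lutidine to the tetrasubstituted allyl cation. A cyclobutanol methylene then shifts to the C5 face anti to the C10 methyl (substrate control only), and the route is rejoined at 17.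

Step 16. Facial selectivity at the C1 carbonyl may be poor or reversed, because its two faces are flanked by the similar methyl-bearing carbons C6 and C10 and the catalyst must override this. The fallback gives up reagent control and sets out from 20. Achiral 1,2-reduction (iBu2AlH, toluene, −78 °C) gives 21 together with its C1 epimer (1R,5S,10S)-3-(1-ethoxyethenyl)-6,10-dimethylspiro[4.5]deca-2,6-dien-1-ol F2. The epimers are separated on triethylamine-deactivated silica and F2 is returned to 20 by oxidation with MnO2. The route is rejoined at 21, which is hydrolysed as in step 16.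

Step 3. Bromide may be delivered at the alkoxy-bearing carbon, or simple dealkylation to the dione may occur; either would scramble the position of bromine relative to the CHMe group. The fallback sets out from 4. Aqueous acid hydrolysis gives 2,4-dimethylcyclohexane-1,3-dione F3. Bromination with Ph3P·Br2 and Et3N in CH2Cl2 then gives 5 together with the regioisomer rac-3-bromo-2,6-dimethylcyclohex-2-en-1-one F4. 5 is expected to be the minor component and is isolated by chromatography. The route is rejoined at 5.

Further compounds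
F1 | step 12 | (1S,4S)-3-(1-hydroxy-3,3-dimethoxycyclobutyl)-2,4-dimethylcyclohex-2-en-1-yl trifluoroacetate | FC(F)(F)C(=O)O[C@H]1CC[C@H](C)C(=C1C)C1(O)CC(OC)(OC)C1
F2 | step 16 | (1R,5S,10S)-3-(1-ethoxyethenyl)-6,10-dimethylspiro[4.5]deca-2,6-dien-1-ol | CCOC(=C)C1=C[C@@H](O)[C@]2(C1)C(C)=CCC[C@@H]2C
F3 | step 3 | 2,4-dimethylcyclohexane-1,3-dione | CC1CCC(=O)C(C)C1=O
F4 | step 3 | rac-3-bromo-2,6-dimethylcyclohex-2-en-1-one | CC1CCC(Br)=C(C)C1=O
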